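A factor of 2.74 comes out of the last two blue readings; averaged with the grey run, it is what I carry through this flask.

| flask | starting material | gas phase | remark | time |
|---|---|---|---|---|
| blue | 0.016 M | 6.6 mM (held) | run made earlier |  |
| grey | 0.036 M | 6.6 mM (held) | run made earlier |  |
| flask | 0.024 M | 6.6 mM (held) |  | 1.5 h |

- blue (time / min: target / %, starting material / %): 6.00: 9.8, 85.6; 12.0: 19.2, 70.4; 25.0: 19.6, 43.8; 50.0: 7.2, 12.6
- grey (time / min: target / %, starting material / %): 6.00: 7.8, 90.5; 12.0: 14.6, 80.3; 25.0: 19.9, 62.8; 50.0: 17.9, 35.9

(readings scatter by 0.5 percentage points)

* the moment within 1.5 h at which there is most target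
* the amount of target, in percent of the starting material charged, at that time

- at the start none of the gas is dissolved
- steps under discussion: dissolved gas -> decomposition product; starting material + dissolved gas -> target; gas phase <-> dissolved gas; 2 dissolved gas -> homo dimer; dissolved gas + target -> over-reacted product

Between those readings I replace the curve of target over starting material by its mean:

factor = (starting material lost + target lost) / (starting material lost × mean of target/starting material)

The grey run gives 2.63, so I take 2.69, the selectivity factor: how many times more readily dissolved gas takes target than starting material at equal amounts. Both steps use that gas, so its level cancels. With s the fraction of starting material left: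

target = (s − s^factor) / (factor − 1)

s at the top = 55.7%

target at the top = s / factor = 20.7%

As a test, the curve gives 18.6% at the unused blue reading of 19.2%, and 14.7% at the grey 14.6%. The factor gives a height but no time, so I go back to the readings: interpolating them puts that s at 18.4 min in blue and 30.4 min in grey. Taken linearly in charge, that is my estimate of 0.387 h for the peak in this flask.

The forecast says 20.8% at 0.39 h, “whatever the concentration” for the height.

The flask gives 20.6% at 0.391 h.

    dissolved gas → decomposition product (k = 5.00 × 10⁻⁵ min⁻¹)
    starting material + dissolved gas → target (k = 17.0 L mol⁻¹ min⁻¹)
    gas phase ⇌ dissolved gas, rate k3*(csat - [dissolved gas]) (kL = 0.150 min⁻¹)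
    2 dissolved gas → homo dimer (k = 2.10 L mol⁻¹ min⁻¹)
    dissolved gas + target → over-reacted product (k = 46.0 L mol⁻¹ min⁻¹)

At the best time this flask holds 55.8% starting material, and dividing by the factor gives 20.7% target, the level at which making and loss balance. Without the step from target to over-reacted product, the highest target in this flask is 99.8% instead of 20.6%.

A neighbour flask stopped at 25 min holds 53.5% starting material, so the factor gives 20.7% target; the computed amount is 20.6%.

The readings stem from a simulated flask with made-up constants; the scatter is artificial.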